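Amounts first, for whoever takes this bench over. The pump brings the whole charge of free monomer in over 5.0 h, so I know how much has gone in at each reading. Free monomer and monomer in chains together fall short of that amount, and I call the shortfall the third pool.

the same everywhere: initiator 0.5 mol%

| flask | free monomer | transfer agent | remark | time |
|---|---|---|---|---|
| blue | 1.4 M (fed, over 5.0 h) | 0.87 M | run made earlier; the fed solution adds 0.25 times the starting volume |  |
| grey | 2.2 M (fed, over 5.0 h) | 0.87 M | run made earlier; the fed solution adds 0.25 times the starting volume |  |
| red | 2.9 M (fed, over 5.0 h) | 1.7 M | run made earlier; the fed solution adds 0.25 times the starting volume |  |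
| flask | 2.9 M (fed, over 5.0 h) | 0.870 M | the fed solution adds 0.25 times the starting volume | 5.0 h |

| run | time / h | monomer in chains / % | free monomer / % |
|---|---|---|---|
| blue | 0.833 | 0.1 | 16.4 |
| blue | 1.33 | 1.1 | 24.6 |
| blue | 1.50 | 1.6 | 26.9 |
| blue | 2.50 | 5.8 | 40.8 |
| blue | 4.00 | 7.5 | 59.0 |
| blue | 5.00 | 6.5 | 72.7 |
| grey | 0.833 | 0.9 | 16.3 |
| grey | 1.33 | 3.7 | 22.3 |
| grey | 1.50 | 3.6 | 24.8 |
| grey | 2.50 | 8.3 | 33.9 |
| grey | 4.00 | 9.4 | 50.1 |
| grey | 5.00 | 8.7 | 65.0 |
| red | 0.833 | 1.7 | 15.6 |
| red | 1.33 | 3.4 | 21.8 |
| red | 2.00 | 6.6 | 29.0 |
| red | 3.00 | 6.6 | 42.5 |
| red | 5.00 | 3.5 | 77.7 |

(each reading ± 0.5 percentage points)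

- the moment within 5.0 h at which there is most monomer in chains
- the amount of monomer in chains, in percent of the free monomer charged, at that time
- the first time at which monomer in chains reaches 3.5%, in the same percent

- amounts are per litre of the starting volume; all of the dose is in the solution fed
- the analysis behind the earlier runs scatters by 0.5 percentage points, standard deviation
- percentages count the whole charge, also what has not yet gone in
- a reading or a percentage of monomer in chains counts all its forms, free or not

I read grey, since its [transfer agent] of 0.87 M matches the flask's 0.870 M. Between 2.50 h and 5.00 h its third pool gains 18 percentage points, while its monomer in chains averages 8.93%. If the pool fills in proportion to monomer in chains, integrating that rate makes the gain equal a constant times the average times the interval. This gives a drain constant of 0.829 /h, a first-order rate constant, as a reading that carries 0.5 points of scatter. Multiplied by the level in chains and the dosing time, it gives the share of the pump's flow leaving chains: 38.9% for grey at 4.00 h. I expect a higher share in this flask, which has more free monomer than grey. Red differs from grey in both free monomer and transfer agent, so I take no rule on the transfer agent from red.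

The forecast, meant to “extrapolate the monomer trend with diminishing returns”, gives 10.5% at 3.3 h and the level at 1.2 h.

The flask gives 11.6% at 3.30 h and reaches 3.5% at 1.24 h. At that best time it holds 37.5% free monomer and 16.9% isomer of the product, which is my third pool.

    monomer in chains ⇌ isomer of the product (K = 19.0, k = 0.0150 /min)
    crystals ⇌ monomer in chains, rate k2*(cs2 - [monomer in chains]) while solid is left; crystals form when [monomer in chains] > cs2 (solubility = 0.970 M, k = 0.160 /min)
    free monomer + initiator → living end + monomer in chains (k = 0.0420 /M/min)
    living end + transfer agent → dead chain (kL = 0.0140 /M/min)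
    free monomer + living end → monomer in chains + living end, rate k5*[living end]*[free monomer] (k = 1.30 /M/min)

Reckoned with my drain constant, which is a reading of the net filling of the third pool, the flow into that pool in this flask at the best time is 48.0% of the pump's flow, more than the same reckoning gives for grey. A neighbouring flask charged with 0.35 M of transfer agent ends with 17.3% in chains, which the same reading turns into an estimated net flow of 71.7% of the pump's.

The numbers in the tables were generated by integration for an exercise; noise was put on by code.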